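Late in the closed-flask runs, intermediate A reads the same fraction of the charge from two different charges: 49% at 6.00 min from 1 M, and 49% at 6.00 min from 0.67 M.

| flask | starting material | remark | time |
|---|---|---|---|
| north-east | 1 M | run made earlier |  |
| west | 0.67 M | run made earlier |  |
| south | 1.5 M | run made earlier |  |
| noon | 1.0 M | everything together in a closed stirred flask, run for 10 min | 10 min |
| dusk | 1.0 M | a single well-mixed tank run continuously and read at steady state, 10 min in it on average |  |
| dawn | 1.0 M | plug flow through a tube for 10 min, no back-mixing | 10 min |

- north-east (time / min: intermediate A / %, target / %): 0.500: 68, 0; 0.833: 84, 0; 1.50: 84, 0; 3.00: 71, 3; 6.00: 49, 3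
- west (time / min: intermediate A / %, target / %): 1.00: 85, 0; 3.00: 73, 1; 6.00: 49, 3; 8.00: 41, 1; 12.0: 22, 2
- south (time / min: intermediate A / %, target / %): 2.50: 73, 0; 5.00: 54, 3; 8.00: 39, 3; 10.0: 32, 4; 12.0: 20, 6

(each reading ± 2 percentage points)

- the stated concentrations are those of everything mixed, before any reaction; amounts are the same in each set-up
- the earlier runs were made in a closed, stirred flask

- the set-up with the highest amount of intermediate A at the outlet or at the end, in percent of the starting material put in ("none" if the first two lie within 2 percentage points) (noon / dusk / dawn / none)
- amount of intermediate A at the outlet or at the end, in percent of the starting material put in, noon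
- amount of intermediate A at the outlet or at the end, in percent of the starting material put in, dusk
- amount of intermediate A at the outlet or at the end, in percent of the starting material put in, dawn

So you can treat the decline as first order. From the west readings, 73% at 3.00 min and 22% at 12.0 min, you read 7.50 min as the lifetime of intermediate A, its mean survival time once made.

In noon, the closed flask, and in dawn, the tube, each portion of the charge spends 10 min, so I carry the 3.00 min reading forward and get 28.7% in each. In dusk, the tank, the same 10 min is only an average. It equals 1.33 lifetimes (the Damköhler number), more than one. Taking the charge as converted to intermediate A, I divide it by one plus that number and get 42.9%.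

The forecast says dusk, with 29% for noon, 42% for dusk against my 42.9%, and 29% for dawn: “back-mixing helps because its residence-time distribution leaves some material young”.

The simulation gives dusk, with 28.9% for noon, 42.1% for dusk and 28.9% for dawn.

    intermediate C ⇌ target (K = 1.80, k = 0.00100 s⁻¹)
    starting material → intermediate A (k = 0.0460 s⁻¹)
    intermediate A → intermediate B (k = 9.50 × 10⁻⁴ s⁻¹)
    intermediate A → side product (k = 0.00120 s⁻¹)
    intermediate B → intermediate C (k = 0.00180 s⁻¹)

Now read dawn later, at 25 min. That is 2.93 lifetimes past the 3.00 min reading, so the lifetime predicts 3.89% of the charge as intermediate A. The dawn tube read at 25 min holds 4.17% of the charge as intermediate A.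

(The data are calculated for an exercise; noise was put on by code.)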